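In a one-step world free monomer simply passes into chains, and the south and south-west readings show just such a fraction in chains. Length needs a second amount.

| flask | free monomer | transfer agent | protic impurity | initiator | remark | time |
|---|---|---|---|---|---|---|
| south | 16 mM (fed, over 10 h) | 4.8 mM | 1.6 mM | 1.6 mM | the very flask that is asked about, followed so far |  |
| south-west | 16 mM (fed, over 10 h) | 4.8 mM | 1.6 mM | 3.2 mM | run made earlier |  |
| flask | 16 mM (fed, over 10 h) | 4.80 mM | 1.60 mM | 1.6 mM |  | 10 h |

| run | time / h | monomer in chains / % | free monomer / % |
|---|---|---|---|
| south | 0.500 | 0.3 | 4.9 |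
| south | 1.00 | 0.2 | 8.7 |
| south | 1.50 | 2.8 | 13.3 |
| south | 2.50 | 4.0 | 19.0 |
| south | 3.00 | 5.7 | 19.9 |
| south | 4.00 | 11.3 | 24.4 |
| south-west | 0.500 | 0.5 | 3.0 |
| south-west | 1.00 | 2.0 | 8.3 |
| south-west | 1.50 | 3.3 | 10.9 |
| south-west | 2.50 | 8.1 | 15.1 |
| south-west | 3.00 | 11.2 | 16.0 |
| south-west | 4.00 | 18.3 | 18.1 |

(scatter of a reading: 1 percentage point)

- the average divides the monomer in chains by the number of chains begun, living and dead together
- the numbers in the tables scatter by 1 percentage point (one standard deviation)
- the earlier runs do not show the number of chains; that part of a forecast is a guess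
- percentages count the whole charge, also what has not yet gone in

1. whether the average number of monomer units in a chain (chains begun, living or dead) reaches 10 by 10 h (yes / no)
2. average number of monomer units in a chain (chains begun, living or dead) at 10 h

Length is monomer in chains over chains begun. Two charges frame it: c(free monomer), 16 mM, and c(initiator), 1.6 mM. Their ratio is 10.0, the charge length, the units charged per initiator (the target degree of polymerisation).

The reckoning here is not the forecast's, and it rests on a guess: each initiator used begins one chain. Length is then the charge length times the fraction in chains, divided by the fraction of initiator used. The south run reads 24.4 % free monomer at 4.00 h. If free monomer stays above that, chains hold under 75.6 %. If the whole 1.6 mM of initiator has reacted by then, length stays under 7.56, short of 10.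

The forecast says no, with length 3 (range 1.5 to 5) from about 2.5 mM of chains, and it warns: “number of chains is not measured, so this is a guess”.

The flask gives no, with length 6.22.

    free monomer + initiator → living end + monomer in chains (k = 1.50 M⁻¹ min⁻¹)
    free monomer + living end → monomer in chains + living end, rate k2*[living end]*[free monomer] (k = 3.40 M⁻¹ min⁻¹)
    living end + transfer agent → dead chain (kL = 0.0200 M⁻¹ min⁻¹)
    free monomer → uncatalysed product (k = 2.90 × 10⁻⁴ min⁻¹)
    protic impurity + free monomer → quenched substrate (k = 0.670 M⁻¹ min⁻¹)

In this flask the initiator's half-life by its step with free monomer at 6.99 h is 1.7 h, shorter than the dosing time of 10 h, and 4.01 % of it is left at 10.0 h. Chains begun, living end plus dead chain, stand at 1.54 mM, against the forecast's about 2.5 mM. The charge length times 59.7 % in chains, over the 96.0 % of initiator used, gives 6.22.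

A neighbour flask, charged with 27 mM of free monomer, has a charge length of 16.9. With 62.3 % in chains and 0.505 % of its initiator left at 10.0 h, that reckons to 10.6, and the computed length is 10.6.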